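Amounts opened the meeting: G at two charges, and in the cedar run Q added as well.

| flask | G | Q | time |
|---|---|---|---|
| birch | 0.300 M |  |  |
| cedar | 0.300 M | 0.0900 M |  |
| oak | 0.600 M |  |  |
| elm | 0.150 M |  | 65 min |

| birch run: time / min | birch run: [Q] / M | cedar run: time / min | cedar run: [Q] / M | oak run: time / min | oak run: [Q] / M |
|---|---|---|---|---|---|
| 2.3 | 0.0106 | 2.3 | 0.1001 | 2.3 | 0.0219 |
| 7.1 | 0.0436 | 7.1 | 0.1360 | 7.1 | 0.0915 |
| 14 | 0.0940 | 14 | 0.1878 | 14 | 0.1894 |
| 21 | 0.1376 | 21 | 0.2265 | 21 | 0.2769 |
| 31 | 0.1824 | 31 | 0.2739 | 31 | 0.3700 |
| 41 | 0.2207 | 41 | 0.3066 | 41 | 0.4318 |
| 52 | 0.2419 | 52 | 0.3331 | 52 | 0.4833 |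
| 65 | 0.2622 | 65 | 0.3493 | 65 | 0.5250 |

(scatter of a reading: 0.002 M)

- the exponent of [G] in the starting rate at the charge of the birch run (at the point where two percent of the G have become Q) (one fixed amount of Q, the same in the runs compared)
- Q in the elm run at 65 min, as a share of the G charged
- which of these the readings show (the product speeds the reaction / two substrates go astray together / an uncatalysed path runs beside)

- Overall: G -> Q.
- Constant volume, constant temperature.
- An order is taken over about fifteen percent of the charge, up and down.

The first speaker looked at the part of the charge not yet turned into Q at a given time. She read it in the oak run at 65 min as 12.5%, and in the birch run, at half that charge, as 12.6%. She named this the unturned share. She argued that in first-order steps it does not depend on the charge. She therefore put the elm run at 87.5%.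

The second speaker counted the Q gained in the cedar run, 86.4% of its charge, and said that added Q speeds nothing. He also noted that the mean birch rate rises from 0.00461 M min⁻¹ over the first interval to 0.00688 M min⁻¹ over the next. The oak run reaches a fixed amount of Q sooner, inside this lag. So he expected an exponent below one, without giving a figure.

The forecast gave an exponent of 1, a share of 87.5%, and the reading "an uncatalysed path runs beside". Its ground was: “That leaves a simple first-order path as the best of the three options”. Its share matches the first speaker's, but its exponent differs from the second speaker's expectation.

The flask gives an exponent of 0.70, a share of 87.3%, and "an uncatalysed path runs beside".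

    G → X (0.02508 min⁻¹)
    X → Q (0.3636 min⁻¹)
    G → Q (0.007740 min⁻¹)

The elm run leaves 12.7% unturned, against the 12.5% read in the oak run. At the fixed amount of Q, the oak rate stands at 1.6 times the birch rate, and there the forecast's exponent parts from the flask. G that goes through X stays unturned until X gives Q, so this rule is not claimed for that route. The direct path from G to Q gives Q at once, and with k as its constant it cuts the unturned share by a factor close to exp(−kt). Taking that path out of the elm run therefore multiplies 12.5% by about 1.65, which leaves about 79.3% of the charge as Q. The simulated run without that path gives 79.0%, so the path is worth 8.3 percentage points.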